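**Plan** (chromanone numbering: O1, C2–C4, C4a, C5–C8, C8a; C9 is the carbinol carbon; ring A is the benzo ring, ring C the hemiacetal ring)
1. Retrosynthesis: ring C is opened at the hemiacetal bond O1–C2, the formyl carbon C2 is cut from C3, and the aryl ketone is cut at C4–C4a. This leaves a ring A bromide and an (S)-3-aryl-3-silyloxypropanal. Ring A is then cut at C5–C4a, C8–C8a and C5–C6 into a 3-siloxy-4-methoxycyclobutenone and a siloxyethyne.
2. Enabling feature: on ring A, C5–OH and C8a–O1 stand 1,3 across C4a (a resorcinol unit), while C6–OMe, C7–O and C8–Me are contiguous. A vinylketene–siloxyalkyne benzannulation gives this pattern with C5–OH free and O7/O1 silylated.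
3. Forward: ring A is made first from three two-carbon pieces. The C4–C3–C9 chain is joined at C4a (aryllithium plus aldehyde, then oxidation), C2 is added by Claisen formylation, and ring C closes last on O1 when the aryl silyl ethers fall.
4. Stereochemistry: C9 (S) comes from Noyori hydrogenation with (R)-BINAP. C3 and C2 are set in the hemiacetal closure under thermodynamic control relayed from C9.

Key step: step 4

Assumption: C2 (hemiacetal) and C3 (between C4=O and the hemiacetal carbon) equilibrate by ring–chain tautomerism, so the (2S,3R) arrangement of the target is taken to be the thermodynamically preferred one for the fixed (S)-C9 centre.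

**Step 1**
Reactants: 1 propyne
Product: 4 triisopropyl(prop-1-yn-1-yloxy)silane, via 1-propynyllithium 2 (not isolated), via lithium propynolate 3 (not isolated)
Conditions: n-BuLi, THF, −78 °C; t-BuOOLi (from t-BuOOH + LiN(SiMe3)2), −78 → −10 °C; TIPSOTf, −78 → 0 °C; then H2O
Reagents that add atoms: tert-butyl hydroperoxide CC(C)(C)OO; triisopropylsilyl triflate CC(C)[Si](OS(=O)(=O)C(F)(F)F)(C(C)C)C(C)C
Why: The lithium acetylide is oxidised at carbon by lithium tert-butyl peroxide to the ynolate (acetylide-to-ynolate oxidation), and the bulky silyl triflate traps it on oxygen, the usual access to triisopropylsilyl ynol ethers.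

**Step 2**
Reactants: 5 methoxyacetyl chloride; 4 triisopropyl(prop-1-yn-1-yloxy)silane
Product: 7 4-methoxy-2-methyl-3-(triisopropylsilyloxy)cyclobut-2-en-1-one (racemic), via methoxyketene 6 (not isolated)
Conditions: Et3N, Et2O, 0 °C → rt, 5 added slowly
Reagents that add atoms: none
Why: Dehydrochlorination gives methoxyketene, whose carbonyl carbon is attacked by the methyl-bearing carbon of the electron-rich siloxyalkyne, so the ketene–alkyne [2+2] cycloaddition places methyl at C2, the siloxy group at C3 and OMe at C4; the sp3 centre is racemic and is lost in step 4.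

**Step 3**
Reactants: 8 acetylene
Product: 11 (ethynyloxy)triisopropylsilane, via lithium acetylide 9 (not isolated), via lithium ethynolate 10 (not isolated)
Conditions: n-BuLi, THF, −78 °C (excess acetylene); t-BuOOLi (from t-BuOOH + LiN(SiMe3)2), −78 → −35 °C; TIPSOTf, −78 → 0 °C; then H2O
Reagents that add atoms: tert-butyl hydroperoxide CC(C)(C)OO; triisopropylsilyl triflate CC(C)[Si](OS(=O)(=O)C(F)(F)F)(C(C)C)C(C)C
Why: The same acetylide-to-ynolate oxidation and O-silylation as in step 1, applied to monolithium acetylide kept cold enough to avoid disproportionation, should give the parent siloxyalkyne.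

**Step 4**
Reactants: 7 4-methoxy-2-methyl-3-(triisopropylsilyloxy)cyclobut-2-en-1-one; 11 (ethynyloxy)triisopropylsilane
Product: 16 2-methoxy-4-methyl-3,5-bis(triisopropylsilyloxy)phenol, via siloxyvinylketene 12 (not isolated), via vinylcyclobutenone 13 (not isolated), via dienylketene 14 (not isolated), via cyclohexadienone 15 (not isolated)
Conditions: toluene, 110 °C, sealed vessel; 7 added slowly to 11 (2 equiv)
Reagents that add atoms: none
Why: Thermal 4π electrocyclic opening of 7 (OMe rotating outward) gives vinylketene 12, whose ketene carbon (future C5) is attacked by the terminal carbon of 11 in a regioselective [2+2] cycloaddition that forms C5–C4a and C8–C8a. Vinylcyclobutenone 13 reopens to dienylketene 14, and ring A closes by 6π electrocyclisation (C5–C6), after which dienone 15 tautomerises to the phenol. This is the Danheiser benzannulation of a cyclobutenone with a trialkylsilyloxyalkyne, which gives resorcinol monosilyl ethers. No stereocentre is formed, and the racemic centre of 7 becomes aromatic C6. The selectivity needed is regiochemical and is secured by the polarised siloxyalkyne, whose carbon β to oxygen bonds to the ketene carbon, so C5–OH emerges free while O1 and O7 carry TIPS; excess alkyne and slow addition of 7 keep the product phenol from acylating the ketene.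

**Step 5**
Reactants: 16 2-methoxy-4-methyl-3,5-bis(triisopropylsilyloxy)phenol
Product: 17 1-(benzyloxy)-2-methoxy-4-methyl-3,5-bis(triisopropylsilyloxy)benzene
Conditions: BnBr, K2CO3, n-Bu4NI (cat.), acetone, reflux
Reagents that add atoms: benzyl bromide BrCc1ccccc1
Why: Williamson etherification of the only free phenol marks O5 with a group that survives fluoride; the silyl ethers are not on adjacent oxygens, so they cannot migrate to the phenoxide.

**Step 6**
Reactants: 17 1-(benzyloxy)-2-methoxy-4-methyl-3,5-bis(triisopropylsilyloxy)benzene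
Product: 18 1-(benzyloxy)-6-bromo-2-methoxy-4-methyl-3,5-bis(triisopropylsilyloxy)benzene
Conditions: NBS, MeCN, 0 °C, dark
Reagents that add atoms: N-bromosuccinimide O=C1CCC(=O)N1Br
Why: Electrophilic aromatic bromination can only occur at C4a, the single unsubstituted ring position, which is activated by two ortho oxygens and one para oxygen.

**Step 7**
Reactants: 19 4'-(benzyloxy)acetophenone
Product: 20 methyl 3-[4-(benzyloxy)phenyl]-3-oxopropanoate
Conditions: NaH, (MeO)2CO, THF, reflux; then AcOH
Reagents that add atoms: dimethyl carbonate COC(=O)OC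
Why: Crossed Claisen condensation: the ketone enolate is C-acylated by the non-enolisable carbonate, and deprotonation of the β-keto ester drives the reaction.

**Step 8**
Reactants: 20 methyl 3-[4-(benzyloxy)phenyl]-3-oxopropanoate
Product: 21 methyl (S)-3-[4-(benzyloxy)phenyl]-3-hydroxypropanoate
Conditions: H2 (50 atm), RuCl2[(R)-BINAP] (cat.), MeOH, 50 °C
Reagents that add atoms: none
Why: Noyori asymmetric hydrogenation of a β-keto ester: the chelated substrate receives hydride on one carbonyl face from the (R)-BINAP–ruthenium hydride, giving the (S)-carbinol that becomes C9, and the aryl benzyl ether is inert to this homogeneous catalyst.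

**Step 9**
Reactants: 21 methyl (S)-3-[4-(benzyloxy)phenyl]-3-hydroxypropanoate
Product: 22 methyl (S)-3-[4-(benzyloxy)phenyl]-3-(tert-butyldimethylsilyloxy)propanoate
Conditions: TBSCl, imidazole, DMF, rt
Reagents that add atoms: tert-butyldimethylsilyl chloride CC(C)(C)[Si](C)(C)Cl
Why: Standard silylation of a secondary alcohol; the alkyl TBS ether is cleaved by fluoride more slowly than the aryl TIPS ethers, which step 14 uses.

**Step 10**
Reactants: 22 methyl (S)-3-[4-(benzyloxy)phenyl]-3-(tert-butyldimethylsilyloxy)propanoate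
Product: 23 (S)-3-[4-(benzyloxy)phenyl]-3-(tert-butyldimethylsilyloxy)propanal
Conditions: i-Bu2AlH, CH2Cl2, −78 °C; then aq. potassium sodium tartrate
Reagents that add atoms: none
Why: Partial ester reduction: at −78 °C i-Bu2AlH stops at the aluminium hemiacetal, which releases the aldehyde on work-up without touching C9.

**Step 11**
Reactants: 18 1-(benzyloxy)-6-bromo-2-methoxy-4-methyl-3,5-bis(triisopropylsilyloxy)benzene; 23 (S)-3-[4-(benzyloxy)phenyl]-3-(tert-butyldimethylsilyloxy)propanal
Product: 25 (3S)-1-[2-(benzyloxy)-3-methoxy-5-methyl-4,6-bis(triisopropylsilyloxy)phenyl]-3-[4-(benzyloxy)phenyl]-3-(tert-butyldimethylsilyloxy)propan-1-ol as a mixture of C1 epimers, via aryllithium 24 (not isolated)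
Conditions: t-BuLi (2 equiv), THF, −78 °C; then 23, −78 °C; then H2O
Reagents that add atoms: none
Why: Bromine–lithium exchange followed by 1,2-addition to the aldehyde forms C4a–C4; the bulky TIPS group makes anionic O-to-C silyl migration slow at −78 °C, and the uncontrolled carbinol centre is removed in step 12.

**Step 12**
Reactants: 25 the carbinol mixture from step 11
Product: 26 (S)-1-[2-(benzyloxy)-3-methoxy-5-methyl-4,6-bis(triisopropylsilyloxy)phenyl]-3-[4-(benzyloxy)phenyl]-3-(tert-butyldimethylsilyloxy)propan-1-one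
Conditions: Dess–Martin periodinane, pyridine, CH2Cl2, 0 °C → rt
Reagents that add atoms: none
Why: Dess–Martin oxidation converts both epimers into one aryl ketone under buffered conditions that spare the silyl ethers, the benzyl ethers and the electron-rich ring.

**Step 13**
Reactants: 26 the aryl ketone from step 12
Product: 28 (3S)-2-[2-(benzyloxy)-3-methoxy-5-methyl-4,6-bis(triisopropylsilyloxy)benzoyl]-3-[4-(benzyloxy)phenyl]-3-(tert-butyldimethylsilyloxy)propanal (C2 of the propanal stereolabile; largely the hydroxymethylene enol), via lithium enolate 27 (not isolated)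
Conditions: LiN(i-Pr)2, THF, −78 °C; HCO2CH2CF3, −78 °C; AcOH quench at −78 °C
Reagents that add atoms: 2,2,2-trifluoroethyl formate O=COCC(F)(F)F
Why: Crossed Claisen formylation: the kinetic lithium enolate (only the C3 methylene is enolisable) is C-formylated by the activated formate at −78 °C, where β-elimination of the C9 silyloxy group is slow, and the product stays as its chelated enolate until the cold acidic quench; C3 remains stereolabile here.

**Step 14**
Reactants: 28 the formyl ketone from step 13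
Product: 31 (2S,3R)-5-(benzyloxy)-3-{(S)-[4-(benzyloxy)phenyl](hydroxy)methyl}-2,7-dihydroxy-6-methoxy-8-methylchroman-4-one, via open-chain diphenol 29 (not isolated), via lactol silyl ether 30 (not isolated)
Conditions: n-Bu4NF/AcOH (1:1), THF, 0 °C → rt
Reagents that add atoms: none
Why: Fluoride cleaves the two aryl silyl ethers first, and because O5 is benzylated only the C8a phenol can add to the formyl group (6-exo hemiacetalisation, as in the classical 2-hydroxychromanone synthesis from o-hydroxyaryl ketones), so the slower loss of the C9 silyl group happens on a simple ketone and retro-aldol cleavage is avoided in the acetate buffer; C3 and C2 are set here under thermodynamic control by ring–chain equilibration, relayed from C9, as the 2,3-trans hemiacetal.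

**Step 15**
Reactants: 31 the dibenzyl lactol from step 14
Product: 32 (2S,3R)-2,5,7-trihydroxy-3-[(S)-hydroxy(4-hydroxyphenyl)methyl]-6-methoxy-8-methylchroman-4-one
Conditions: H2 (1 atm), 10% Pd/C, EtOAc, rt, stopped after two equivalents of H2
Reagents that add atoms: none
Why: Hydrogenolysis of the two aryl benzyl ethers in a neutral aprotic solvent is faster than C–O cleavage of the secondary benzylic alcohol and leaves the hemiacetal, the ketone and the three stereocentres untouched, the freed C5–OH being held by a hydrogen bond to C4=O.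

**Compound list**
1 | propyne | CC#C | starting material
2 | 1-propynyllithium (not isolated) | CC#C[Li] | intermediate
3 | lithium prop-1-yn-1-olate (not isolated) | CC#CO[Li] | intermediate
4 | triisopropyl(prop-1-yn-1-yloxy)silane | CC#CO[Si](C(C)C)(C(C)C)C(C)C | intermediate
5 | methoxyacetyl chloride | COCC(=O)Cl | starting material
6 | methoxyketene (not isolated) | COC=C=O | intermediate
7 | 4-methoxy-2-methyl-3-(triisopropylsilyloxy)cyclobut-2-en-1-one, racemic | COC1C(=O)C(C)=C1O[Si](C(C)C)(C(C)C)C(C)C | intermediate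
8 | acetylene | C#C | starting material
9 | lithium acetylide (not isolated) | C#C[Li] | intermediate
10 | lithium ethynolate (not isolated) | C#CO[Li] | intermediate
11 | (ethynyloxy)triisopropylsilane | C#CO[Si](C(C)C)(C(C)C)C(C)C | intermediate
12 | (Z)-4-methoxy-2-methyl-3-(triisopropylsilyloxy)buta-1,3-dien-1-one (not isolated) | O=C=C(C)/C(O[Si](C(C)C)(C(C)C)C(C)C)=C/OC | intermediate
13 | 4-[(Z)-2-methoxy-1-(triisopropylsilyloxy)ethenyl]-4-methyl-3-(triisopropylsilyloxy)cyclobut-2-en-1-one, racemic (not isolated) | O=C1C=C(O[Si](C(C)C)(C(C)C)C(C)C)C1(C)/C(O[Si](C(C)C)(C(C)C)C(C)C)=C/OC | intermediate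
14 | (3E,5Z)-6-methoxy-4-methyl-3,5-bis(triisopropylsilyloxy)hexa-1,3,5-trien-1-one (not isolated) | O=C=C/C(O[Si](C(C)C)(C(C)C)C(C)C)=C(C)\C(O[Si](C(C)C)(C(C)C)C(C)C)=C\OC | intermediate
15 | 6-methoxy-4-methyl-3,5-bis(triisopropylsilyloxy)cyclohexa-2,4-dien-1-one, racemic (not isolated) | COC1C(=O)C=C(O[Si](C(C)C)(C(C)C)C(C)C)C(C)=C1O[Si](C(C)C)(C(C)C)C(C)C | intermediate
16 | 2-methoxy-4-methyl-3,5-bis(triisopropylsilyloxy)phenol | COc1c(O)cc(O[Si](C(C)C)(C(C)C)C(C)C)c(C)c1O[Si](C(C)C)(C(C)C)C(C)C | intermediate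
17 | 1-(benzyloxy)-2-methoxy-4-methyl-3,5-bis(triisopropylsilyloxy)benzene | COc1c(OCc2ccccc2)cc(O[Si](C(C)C)(C(C)C)C(C)C)c(C)c1O[Si](C(C)C)(C(C)C)C(C)C | intermediate
18 | 1-(benzyloxy)-6-bromo-2-methoxy-4-methyl-3,5-bis(triisopropylsilyloxy)benzene | COc1c(OCc2ccccc2)c(Br)c(O[Si](C(C)C)(C(C)C)C(C)C)c(C)c1O[Si](C(C)C)(C(C)C)C(C)C | intermediate
19 | 4'-(benzyloxy)acetophenone | CC(=O)c1ccc(OCc2ccccc2)cc1 | starting material
20 | methyl 3-[4-(benzyloxy)phenyl]-3-oxopropanoate | COC(=O)CC(=O)c1ccc(OCc2ccccc2)cc1 | intermediate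
21 | methyl (S)-3-[4-(benzyloxy)phenyl]-3-hydroxypropanoate | COC(=O)C[C@H](O)c1ccc(OCc2ccccc2)cc1 | intermediate
22 | methyl (S)-3-[4-(benzyloxy)phenyl]-3-(tert-butyldimethylsilyloxy)propanoate | COC(=O)C[C@H](O[Si](C)(C)C(C)(C)C)c1ccc(OCc2ccccc2)cc1 | intermediate
23 | (S)-3-[4-(benzyloxy)phenyl]-3-(tert-butyldimethylsilyloxy)propanal | O=CC[C@H](O[Si](C)(C)C(C)(C)C)c1ccc(OCc2ccccc2)cc1 | intermediate
24 | [2-(benzyloxy)-3-methoxy-5-methyl-4,6-bis(triisopropylsilyloxy)phenyl]lithium (not isolated) | COc1c(OCc2ccccc2)c([Li])c(O[Si](C(C)C)(C(C)C)C(C)C)c(C)c1O[Si](C(C)C)(C(C)C)C(C)C | intermediate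
25 | (3S)-1-[2-(benzyloxy)-3-methoxy-5-methyl-4,6-bis(triisopropylsilyloxy)phenyl]-3-[4-(benzyloxy)phenyl]-3-(tert-butyldimethylsilyloxy)propan-1-ol, both C1 epimers | COc1c(OCc2ccccc2)c(C(O)C[C@H](O[Si](C)(C)C(C)(C)C)c2ccc(OCc3ccccc3)cc2)c(O[Si](C(C)C)(C(C)C)C(C)C)c(C)c1O[Si](C(C)C)(C(C)C)C(C)C | intermediate
26 | (S)-1-[2-(benzyloxy)-3-methoxy-5-methyl-4,6-bis(triisopropylsilyloxy)phenyl]-3-[4-(benzyloxy)phenyl]-3-(tert-butyldimethylsilyloxy)propan-1-one | COc1c(OCc2ccccc2)c(C(=O)C[C@H](O[Si](C)(C)C(C)(C)C)c2ccc(OCc3ccccc3)cc2)c(O[Si](C(C)C)(C(C)C)C(C)C)c(C)c1O[Si](C(C)C)(C(C)C)C(C)C | intermediate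
27 | lithium (Z)-enolate of 26, C9 S (not isolated) | COc1c(OCc2ccccc2)c(/C(O[Li])=C/[C@H](O[Si](C)(C)C(C)(C)C)c2ccc(OCc3ccccc3)cc2)c(O[Si](C(C)C)(C(C)C)C(C)C)c(C)c1O[Si](C(C)C)(C(C)C)C(C)C | intermediate
28 | (3S)-2-[2-(benzyloxy)-3-methoxy-5-methyl-4,6-bis(triisopropylsilyloxy)benzoyl]-3-[4-(benzyloxy)phenyl]-3-(tert-butyldimethylsilyloxy)propanal, C2 stereolabile (keto–enol tautomers) | COc1c(OCc2ccccc2)c(C(=O)C(C=O)[C@H](O[Si](C)(C)C(C)(C)C)c2ccc(OCc3ccccc3)cc2)c(O[Si](C(C)C)(C(C)C)C(C)C)c(C)c1O[Si](C(C)C)(C(C)C)C(C)C | intermediate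
29 | (3S)-2-[2-(benzyloxy)-4,6-dihydroxy-3-methoxy-5-methylbenzoyl]-3-[4-(benzyloxy)phenyl]-3-(tert-butyldimethylsilyloxy)propanal, C2 stereolabile (not isolated) | COc1c(OCc2ccccc2)c(C(=O)C(C=O)[C@H](O[Si](C)(C)C(C)(C)C)c2ccc(OCc3ccccc3)cc2)c(O)c(C)c1O | intermediate
30 | (2S,3R)-5-(benzyloxy)-3-{(S)-[4-(benzyloxy)phenyl](tert-butyldimethylsilyloxy)methyl}-2,7-dihydroxy-6-methoxy-8-methylchroman-4-one (not isolated) | COc1c(O)c(C)c2c(c1OCc1ccccc1)C(=O)[C@H]([C@H](O[Si](C)(C)C(C)(C)C)c1ccc(OCc3ccccc3)cc1)[C@@H](O)O2 | intermediate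
31 | (2S,3R)-5-(benzyloxy)-3-{(S)-[4-(benzyloxy)phenyl](hydroxy)methyl}-2,7-dihydroxy-6-methoxy-8-methylchroman-4-one | COc1c(O)c(C)c2c(c1OCc1ccccc1)C(=O)[C@H]([C@H](O)c1ccc(OCc3ccccc3)cc1)[C@@H](O)O2 | intermediate
32 | (2S,3R)-2,5,7-trihydroxy-3-[(S)-hydroxy(4-hydroxyphenyl)methyl]-6-methoxy-8-methylchroman-4-one | COc1c(O)c(C)c2c(c1O)C(=O)[C@H]([C@H](O)c1ccc(O)cc1)[C@@H](O)O2 | target

**Step count and risks**
Total: 15 steps. Longest linear sequence: 10 steps (1, 2, 4, 5, 6, 11, 12, 13, 14, 15).

Risk 1, step 4. The electron-rich cyclobutenone may resist ring opening below the temperature at which the alkyne decomposes, or the siloxyvinylketene may be consumed by the product phenol or by oligomerisation before the alkyne traps it. The fallback builds ring A by classical arene chemistry; it sets out from no numbered compound (steps 1–4 are replaced) and comes back at phenol 16. Commercial 2-methylresorcinol F1 is bis-silylated (TIPSCl, imidazole, DMF) to 2,6-bis(triisopropylsilyloxy)toluene F2. Monobromination (NBS, MeCN) gives 1-bromo-3-methyl-2,4-bis(triisopropylsilyloxy)benzene F3. Bromine–lithium exchange (t-BuLi, −78 °C), B(OMe)3 and H2O2/AcOH give 3-methyl-2,4-bis(triisopropylsilyloxy)phenol F4. Mitsunobu methylation (MeOH, PPh3, DIAD) gives 1-methoxy-3-methyl-2,4-bis(triisopropylsilyloxy)benzene F5. Methoxy-directed ortho-lithiation (n-BuLi, TMEDA, Et2O), borylation with B(OMe)3 and oxidation with H2O2/AcOH should then give 16, and the route continues at step 5.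

Risk 2, step 3. Monolithium acetylide may disproportionate to unreactive dilithium carbide before it is oxidised, and the unhindered parent ynolate may be silylated on carbon to give a silylketene. The fallback sets out from cyclobutenone 7 and comes back at bromide 18. (Trimethylsilyl)diazomethane is lithiated (n-BuLi, THF, −78 °C) and carbonylated (CO, 1 atm) to lithium (trimethylsilyl)ethynolate F6 (not isolated). O-Silylation with TIPSOTf gives triisopropyl{[(trimethylsilyl)ethynyl]oxy}silane F7. Heating F7 with 7 as in step 4 should give 2-methoxy-4-methyl-3,5-bis(triisopropylsilyloxy)-6-(trimethylsilyl)phenol F8, with the silicon-bearing alkyne carbon bonding to the ketene carbon. Benzylation as in step 5 gives 1-(benzyloxy)-2-methoxy-4-methyl-3,5-bis(triisopropylsilyloxy)-6-(trimethylsilyl)benzene F9, and ipso-bromodesilylation with NBS gives 18.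

Risk 3, step 13. The enolate may lose silanolate by β-elimination (E1cB) to a chalcone, or enolisation of the hindered ketone may be incomplete. The fallback avoids a free enolate; it sets out from ketone 26 and comes back at formyl ketone 28. Soft enolisation (TMSOTf, Et3N, CH2Cl2, 0 °C) gives the trimethylsilyl enol ether F10. Mukaiyama-type addition to trimethyl orthoformate (BF3·OEt2, CH2Cl2, −78 °C) gives the β-keto dimethyl acetal F11. Mild hydrolysis (AcOH/THF/H2O) gives 28.

**Further compounds**
F1 | step 4 | 2-methylresorcinol | Cc1c(O)cccc1O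
F2 | step 4 | 2,6-bis(triisopropylsilyloxy)toluene | Cc1c(O[Si](C(C)C)(C(C)C)C(C)C)cccc1O[Si](C(C)C)(C(C)C)C(C)C
F3 | step 4 | 1-bromo-3-methyl-2,4-bis(triisopropylsilyloxy)benzene | Cc1c(O[Si](C(C)C)(C(C)C)C(C)C)ccc(Br)c1O[Si](C(C)C)(C(C)C)C(C)C
F4 | step 4 | 3-methyl-2,4-bis(triisopropylsilyloxy)phenol | Cc1c(O[Si](C(C)C)(C(C)C)C(C)C)ccc(O)c1O[Si](C(C)C)(C(C)C)C(C)C
F5 | step 4 | 1-methoxy-3-methyl-2,4-bis(triisopropylsilyloxy)benzene | COc1ccc(O[Si](C(C)C)(C(C)C)C(C)C)c(C)c1O[Si](C(C)C)(C(C)C)C(C)C
F6 | step 3 | lithium (trimethylsilyl)ethynolate | C[Si](C)(C)C#CO[Li]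
F7 | step 3 | triisopropyl{[(trimethylsilyl)ethynyl]oxy}silane | C[Si](C)(C)C#CO[Si](C(C)C)(C(C)C)C(C)C
F8 | step 3 | 2-methoxy-4-methyl-3,5-bis(triisopropylsilyloxy)-6-(trimethylsilyl)phenol | COc1c(O)c([Si](C)(C)C)c(O[Si](C(C)C)(C(C)C)C(C)C)c(C)c1O[Si](C(C)C)(C(C)C)C(C)C
F9 | step 3 | 1-(benzyloxy)-2-methoxy-4-methyl-3,5-bis(triisopropylsilyloxy)-6-(trimethylsilyl)benzene | COc1c(OCc2ccccc2)c([Si](C)(C)C)c(O[Si](C(C)C)(C(C)C)C(C)C)c(C)c1O[Si](C(C)C)(C(C)C)C(C)C
F10 | step 13 | (Z)-trimethylsilyl enol ether of 26, C9 S | COc1c(OCc2ccccc2)c(/C(O[Si](C)(C)C)=C/[C@H](O[Si](C)(C)C(C)(C)C)c2ccc(OCc3ccccc3)cc2)c(O[Si](C(C)C)(C(C)C)C(C)C)c(C)c1O[Si](C(C)C)(C(C)C)C(C)C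
F11 | step 13 | (3S)-1-[2-(benzyloxy)-3-methoxy-5-methyl-4,6-bis(triisopropylsilyloxy)phenyl]-3-[4-(benzyloxy)phenyl]-3-(tert-butyldimethylsilyloxy)-2-(dimethoxymethyl)propan-1-one, both C2 epimers | COc1c(OCc2ccccc2)c(C(=O)C(C(OC)OC)[C@H](O[Si](C)(C)C(C)(C)C)c2ccc(OCc3ccccc3)cc2)c(O[Si](C(C)C)(C(C)C)C(C)C)c(C)c1O[Si](C(C)C)(C(C)C)C(C)C
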